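**Retrosynthetic overview**
- Last bond: the C4′=C5′ alkene of the side chain, by Horner–Wadsworth–Emmons coupling of a tetronic acid aldehyde with a bis-furyl allylic phosphonate.
- The tetronic acid ring is closed by a ring-opening Dieckmann condensation of an enol propanoate held inside a seven-membered lactone. The ring forces the acyl carbon and the methyl-bearing carbon to be cis, which is the 5E geometry (aldol–dehydration of tetronates would give 5Z).
- That lactone, and the only stereocentre, come from an enantioselective Baeyer–Villiger desymmetrization of 4-methylcyclohexanone.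
- Phosphonate: monolithiation of 3,4-dibromofuran and addition to furan-3-carbaldehyde, deoxygenation, Kumada coupling with a homoprenyl Grignard reagent, SeO2 allylic oxidation, Arbuzov-type phosphonylation.
- Ring order: oxepanone formed (step 1), then opened in the same step that closes the furanone (step 4); both furan rings are bought.

**Assumptions**
- The SMILES is taken literally: the exocyclic alkene is 5E (side chain cis to C4–OH) and the methyl-bearing carbon is S.
- Enolates and carbanions made by simple deprotonation are treated as forms of their parent compound and carry no number of their own.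

**Route**

Step 1
Reactants: 1 4-methylcyclohexanone
Product: 2 (5R)-5-methyloxepan-2-one
Conditions: m-CPBA, Sc(OTf)3 (5 mol%), chiral N,N′-dioxide ligand (trimethylene-bridged bis(pipecolic acid 2,6-diisopropylanilide N-oxide), antipode chosen for the R lactone), EtOAc, −20 °C
Reagents that add atoms: 3-chloroperoxybenzoic acid, OOC(=O)c1cccc(Cl)c1
Why: Enantioselective Baeyer–Villiger oxidation, in which the chiral scandium–peracid complex distinguishes the two enantiotopic α-methylene groups of the σ-symmetric ketone during the Criegee migration, so oxygen insertion on one side fixes the methyl-bearing carbon as R (the same spatial arrangement is named S later, once its neighbours change CIP priority).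

Step 2
Reactants: 2 (5R)-5-methyloxepan-2-one
Product: 3 (3RS,5S)-3-hydroxy-5-methyloxepan-2-one
Conditions: NaN(SiMe3)2, THF, −78 °C; 2-(phenylsulfonyl)-3-phenyloxaziridine; then AcOH
Reagents that add atoms: 2-(phenylsulfonyl)-3-phenyloxaziridine, O=S(=O)(N1OC1c1ccccc1)c1ccccc1
Why: Davis α-hydroxylation of the lactone enolate at C3, the only enolizable position; the new carbinol centre is formed as a mixture and is removed in step 3, and C5 is not touched.

Step 3
Reactants: 3 (3RS,5S)-3-hydroxy-5-methyloxepan-2-one; 4 propanoic anhydride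
Product: 6 (5S)-5-methyl-2-oxo-2,5,6,7-tetrahydrooxepin-3-yl propanoate, via (5S)-5-methyloxepane-2,3-dione 5 (not isolated)
Conditions: (COCl)2, DMSO, CH2Cl2, −78 °C; Et3N; then 4, DMAP (cat.), −78 → 0 °C
Reagents that add atoms: none
Why: Swern oxidation to the α-keto lactone followed by DMAP-catalysed O-acylation of its only possible enol; the C3=C4 enol double bond lies inside the seven-membered ring, so the lactone carbonyl and C5 are necessarily cis.

Step 4
Reactants: 6 (5S)-5-methyl-2-oxo-2,5,6,7-tetrahydrooxepin-3-yl propanoate
Product: 7 (5E)-4-hydroxy-5-[(2S)-4-hydroxy-2-methylbutylidene]-3-methylfuran-2(5H)-one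
Conditions: LiN(SiMe3)2 (2.1 equiv), THF, −78 → 0 °C (inverse addition); cold dilute HCl
Reagents that add atoms: none
Why: Proposed new method: ring-opening Dieckmann (intramolecular Claisen) condensation, in which the propanoate enolate attacks the adjacent lactone carbonyl 5-exo and the tetrahedral intermediate expels the ring alkoxide, so the tetronic acid forms with the ring-imposed 5E geometry and the stereocentre is not involved; the closest known reactions are the Dieckmann cyclization of O-acyl α-hydroxy esters to tetronic acids and of enol esters of α-keto esters to pulvinones.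

Step 5
Reactants: 7 (5E)-4-hydroxy-5-[(2S)-4-hydroxy-2-methylbutylidene]-3-methylfuran-2(5H)-one
Product: 8 (5E)-4-hydroxy-3-methyl-5-[(2S)-2-methyl-4-oxobutylidene]furan-2(5H)-one
Conditions: SO3·pyridine (2 equiv), DMSO, iPr2NEt (4 equiv), CH2Cl2, −10 °C; cold pH 3 work-up
Reagents that add atoms: none
Why: Parikh–Doering oxidation of the primary alcohol, with the tetronic acid present as its ammonium salt (a vinylogous carboxylate that should be inert to activated DMSO at low temperature); the aldehyde may rest as its cyclic lactol with the C4–OH, which the E geometry allows.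

Step 6
Reactants: 9 3,4-dibromofuran; 10 furan-3-carbaldehyde
Product: 12 (4-bromofuran-3-yl)(furan-3-yl)methanol, via 3-bromo-4-lithiofuran 11 (not isolated)
Conditions: n-BuLi (1.0 equiv), Et2O, −78 °C; then 10; then H2O
Reagents that add atoms: none
Why: Bromine–lithium exchange at one of the two equivalent C–Br bonds (kept at −78 °C so the 3-furyllithium does not isomerize) and 1,2-addition to the aldehyde; the racemic carbinol centre is removed in step 7.

Step 7
Reactants: 12 (4-bromofuran-3-yl)(furan-3-yl)methanol
Product: 13 3-bromo-4-(furan-3-ylmethyl)furan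
Conditions: Et3SiH (3 equiv), TFA (5 equiv), CH2Cl2, −20 → 0 °C
Reagents that add atoms: none
Why: Ionic hydrogenation, in which the bis-furyl-stabilized carbocation formed by acid is trapped by hydride from the silane.

Step 8
Reactants: 13 3-bromo-4-(furan-3-ylmethyl)furan; 14 5-bromo-2-methylpent-2-ene
Product: 16 3-(furan-3-ylmethyl)-4-(4-methylpent-3-en-1-yl)furan, via (4-methylpent-3-en-1-yl)magnesium bromide 15 (not isolated)
Conditions: Mg, THF, rt; then 13, NiCl2[Ph2P(CH2)3PPh2] (5 mol%), THF, 50 °C
Reagents that add atoms: none
Why: Kumada–Corriu coupling of the 3-bromofuran with a primary alkyl Grignard reagent; the remote trisubstituted alkene is inert.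

Step 9
Reactants: 16 3-(furan-3-ylmethyl)-4-(4-methylpent-3-en-1-yl)furan
Product: 17 (2E)-5-[4-(furan-3-ylmethyl)furan-3-yl]-2-methylpent-2-en-1-ol
Conditions: SeO2 (0.3 equiv), t-BuOOH (2.5 equiv), CH2Cl2, 0 °C → rt
Reagents that add atoms: selenium dioxide (catalytic oxygen carrier), O=[Se]=O; tert-butyl hydroperoxide, CC(C)(C)OO
Why: Selenium dioxide allylic oxidation (ene reaction then [2,3]-sigmatropic shift), which oxidizes the E methyl group of the prenyl terminus and so gives the E allylic alcohol.

Step 10
Reactants: 17 (2E)-5-[4-(furan-3-ylmethyl)furan-3-yl]-2-methylpent-2-en-1-ol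
Product: 18 diethyl {(2E)-5-[4-(furan-3-ylmethyl)furan-3-yl]-2-methylpent-2-en-1-yl}phosphonate
Conditions: P(OEt)3 (3 equiv), ZnI2 (1.5 equiv), THF, reflux
Reagents that add atoms: triethyl phosphite, CCOP(OCC)OCC
Why: Zinc iodide-mediated one-flask Michaelis–Arbuzov-type conversion of a primary allylic alcohol into its diethyl phosphonate at the less hindered allyl terminus, keeping the E alkene.

Step 11
Reactants: 8 (5E)-4-hydroxy-3-methyl-5-[(2S)-2-methyl-4-oxobutylidene]furan-2(5H)-one; 18 diethyl {(2E)-5-[4-(furan-3-ylmethyl)furan-3-yl]-2-methylpent-2-en-1-yl}phosphonate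
Product: 19 (5E)-5-{(2S,4E,6E)-9-[4-(furan-3-ylmethyl)furan-3-yl]-2,6-dimethylnona-4,6-dien-1-ylidene}-4-hydroxy-3-methylfuran-2(5H)-one
Conditions: 18 (2.2 equiv), n-BuLi (2.1 equiv), THF–DMPU, −78 °C; add 8; → rt; cold dilute HCl to pH 3, protect from light
Reagents that add atoms: none
Why: Horner–Wadsworth–Emmons olefination by α-attack of the lithiated allylic phosphonate, which gives the new disubstituted alkene E; the first equivalent of carbanion turns the tetronic acid into its lithium salt, which is unreactive and shields the C–H of the stereocentre from deprotonation.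

**Compound list**
1 | 4-methylcyclohexanone | CC1CCC(=O)CC1 | starting material
2 | (5R)-5-methyloxepan-2-one | O=C1CC[C@@H](C)CCO1 | intermediate
3 | (3RS,5S)-3-hydroxy-5-methyloxepan-2-one (same spatial arrangement at C5 as in 2) | O=C1C(O)C[C@@H](C)CCO1 | intermediate
4 | propanoic anhydride | CCC(=O)OC(=O)CC | starting material
5 | (5S)-5-methyloxepane-2,3-dione | O=C1C(=O)C[C@@H](C)CCO1 | intermediate
6 | (5S)-5-methyl-2-oxo-2,5,6,7-tetrahydrooxepin-3-yl propanoate | CCC(=O)OC1=C[C@@H](C)CCOC1=O | intermediate
7 | (5E)-4-hydroxy-5-[(2S)-4-hydroxy-2-methylbutylidene]-3-methylfuran-2(5H)-one | CC1=C(O)/C(=C\[C@@H](C)CCO)OC1=O | intermediate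
8 | (5E)-4-hydroxy-3-methyl-5-[(2S)-2-methyl-4-oxobutylidene]furan-2(5H)-one | CC1=C(O)/C(=C\[C@@H](C)CC=O)OC1=O | intermediate
9 | 3,4-dibromofuran | Brc1cocc1Br | starting material
10 | furan-3-carbaldehyde | O=Cc1ccoc1 | starting material
11 | 3-bromo-4-lithiofuran | [Li]c1cocc1Br | intermediate
12 | (4-bromofuran-3-yl)(furan-3-yl)methanol (racemic) | OC(c1ccoc1)c1cocc1Br | intermediate
13 | 3-bromo-4-(furan-3-ylmethyl)furan | Brc1cocc1Cc1ccoc1 | intermediate
14 | 5-bromo-2-methylpent-2-ene | CC(C)=CCCBr | starting material
15 | (4-methylpent-3-en-1-yl)magnesium bromide | CC(C)=CCC[Mg]Br | intermediate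
16 | 3-(furan-3-ylmethyl)-4-(4-methylpent-3-en-1-yl)furan | CC(C)=CCCc1cocc1Cc1ccoc1 | intermediate
17 | (2E)-5-[4-(furan-3-ylmethyl)furan-3-yl]-2-methylpent-2-en-1-ol | OC/C(C)=C/CCc1cocc1Cc1ccoc1 | intermediate
18 | diethyl {(2E)-5-[4-(furan-3-ylmethyl)furan-3-yl]-2-methylpent-2-en-1-yl}phosphonate | CCOP(=O)(OCC)C/C(C)=C/CCc1cocc1Cc1ccoc1 | intermediate
19 | (5E)-5-{(2S,4E,6E)-9-[4-(furan-3-ylmethyl)furan-3-yl]-2,6-dimethylnona-4,6-dien-1-ylidene}-4-hydroxy-3-methylfuran-2(5H)-one | CC1=C(O)/C(=C\[C@@H](C)C/C=C/C(C)=C/CCc2cocc2Cc2ccoc2)OC1=O | target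

**Step count**
Total: 11 steps. Longest linear sequence: 6 steps (1 → 2 → 3 → 6 → 7 → 8 → 19; the branch 9 → 12 → 13 → 16 → 17 → 18 → 19 is equally long).

**Steps most likely to fail, with fallbacks**

Step 1 may give insufficient enantiomeric excess, or the wrong antipode, because the only group that distinguishes the two sides of the ketone is a remote methyl. The fallback replaces the oxidation by a desymmetrizing deprotonation; it sets out from 1 and comes back at 2. Compound 1 is deprotonated with the appropriate antipode of lithium bis(1-phenylethyl)amide in THF at −78 °C in the presence of Me3SiCl, giving (R)-4-methyl-1-(trimethylsilyloxy)cyclohexene F1. Ozonolysis in CH2Cl2/MeOH at −78 °C with NaBH4 work-up gives (R)-6-hydroxy-4-methylhexanoic acid F2. Lactonization under high dilution (2,4,6-trichlorobenzoyl chloride, Et3N, DMAP) returns 2.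

Step 4 may fail through loss of methylketene from the enol ester enolate, or through γ-deprotonation at the stereocentre by the amide base. The fallback generates the enolate reductively instead of by deprotonation; it sets out from 3 and comes back at 7. Compound 3 is oxidized as in step 3 to 5, and the enol is acylated with 2-bromopropanoyl bromide and Et3N to give (5S)-5-methyl-2-oxo-2,5,6,7-tetrahydrooxepin-3-yl 2-bromopropanoate F3. SmI2 (2.2 equiv) in THF at −78 °C then forms the samarium enolate without base (Reformatsky-type), and this undergoes the same ring-opening acylation to 7.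

Step 5 may fail through attack of the oxidant on the tetronic acid or through over-oxidation of the cyclic lactol form of 8. The fallback masks the tetronic acid as its methyl ether; it sets out from 7 and comes back at 19. Compound 7 is O-methylated with Me3SiCHN2 in toluene/MeOH to (5E)-5-[(2S)-4-hydroxy-2-methylbutylidene]-4-methoxy-3-methylfuran-2(5H)-one F4. Dess–Martin oxidation gives (5E)-4-methoxy-3-methyl-5-[(2S)-2-methyl-4-oxobutylidene]furan-2(5H)-one F5. The olefination of step 11 with 18 gives the 4-O-methyl ether of the target F6. Demethylation with LiSPr in DMF at room temperature gives 19.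

**Further compounds**
F1 | step 1 | (R)-4-methyl-1-(trimethylsilyloxy)cyclohexene | C[Si](C)(C)OC1=CC[C@H](C)CC1
F2 | step 1 | (R)-6-hydroxy-4-methylhexanoic acid | OC(=O)CC[C@@H](C)CCO
F3 | step 4 | (5S)-5-methyl-2-oxo-2,5,6,7-tetrahydrooxepin-3-yl 2-bromopropanoate | CC(Br)C(=O)OC1=C[C@@H](C)CCOC1=O
F4 | step 5 | (5E)-5-[(2S)-4-hydroxy-2-methylbutylidene]-4-methoxy-3-methylfuran-2(5H)-one | CC1=C(OC)/C(=C\[C@@H](C)CCO)OC1=O
F5 | step 5 | (5E)-4-methoxy-3-methyl-5-[(2S)-2-methyl-4-oxobutylidene]furan-2(5H)-one | CC1=C(OC)/C(=C\[C@@H](C)CC=O)OC1=O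
F6 | step 5 | (5E)-5-{(2S,4E,6E)-9-[4-(furan-3-ylmethyl)furan-3-yl]-2,6-dimethylnona-4,6-dien-1-ylidene}-4-methoxy-3-methylfuran-2(5H)-one | CC1=C(OC)/C(=C\[C@@H](C)C/C=C/C(C)=C/CCc2cocc2Cc2ccoc2)OC1=O
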